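The meeting began with an easy step: substrate used is target plus over-reaction product, since both are read in percent of the substrate charged.

| flask | substrate | reagent | remark | time |
|---|---|---|---|---|
| noon | 0.15 M | 0.15 M | run made earlier |  |
| autumn | 0.15 M | 0.075 M | run made earlier |  |
| winter | 0.15 M | 0.11 M | run made earlier |  |
| dawn | 0.22 M | 0.15 M | run made earlier |  |
| cedar | 0.15 M | 0.150 M (fed, over 50 s) | all else is in the flask from the start; the feed brings no volume worth counting | 4.0 min |
| oak | 0.15 M (fed, over 50 s) | 0.150 M | all else is in the flask from the start; the feed brings no volume worth counting | 4.0 min |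
| larch | 0.15 M | 0.150 M | everything together at the start | 4.0 min |

- noon (time / min: target / %, over-reaction product / %): 0.250: 0, 1; 0.833: 13, 8; 1.33: 19, 13; 2.00: 23, 18; 3.00: 28, 23; 4.00: 28, 26
- autumn (time / min: target / %, over-reaction product / %): 0.417: 0, 0; 0.833: 2, 5; 1.33: 9, 5; 1.50: 8, 6; 2.00: 14, 6; 2.50: 15, 9
- winter (time / min: target / %, over-reaction product / %): 0.200: 1, 0; 0.333: 1, 0; 0.500: 2, 0; 0.833: 8, 4; 1.33: 13, 9; 2.50: 21, 16
- dawn (time / min: target / %, over-reaction product / %): 0.200: 0, 0; 0.333: 8, 2; 0.667: 13, 3; 1.33: 21, 7; 2.50: 31, 11

(readings scatter by 1.5 percentage points)

- a reading or a percentage of target counts all its forms, free or not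

1. the best flask by share of target in target plus over-reaction product; "all alike" if 1.5 percentage points covers them all (cedar / oak / larch / all alike)
2. share of target in target plus over-reaction product at the end, cedar
3. share of target in target plus over-reaction product at the end, oak
4. share of target in target plus over-reaction product at the end, larch

The first speaker proposed following one molecule of reagent. At each fork it either takes a substrate into target or turns a target into over-reaction product. She called f the substrate used per over-reaction product made, a selectivity factor for that fork. In noon, from 0.833 min to 4.00 min, she read f = 1.83, at a mean substrate of 0.0938 M. She supposed f grows in step with substrate. She defined the fork constant K as f divided by the substrate concentration, here 19.6 L mol⁻¹.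

The second speaker wanted another run. Dawn, from 0.667 min to 2.50 min, gave K = 20.8 L mol⁻¹.

The third speaker summed the forks. With x the fraction of substrate left and c its charge, over-reaction product is −ln(x)/(Kc) of the charge. Autumn, with half the reagent, then gives 9.36% at 2.50 min, against 9% read. So reagent seemed to cancel.

Larch repeats noon's charges, whose last reading leaves x = 46.0%. That gives a share of 51.0%. The earlier runs had no feed, and noon already reads 8% of over-reaction product at 0.833 min, the length of the feed, so for cedar and oak the meeting called its figure a judgement. It committed to all flasks alike, near that share. For a repeat, watch the substrate left.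

The forecast gave cedar, with 53%, 47% and 52% for cedar, oak and larch, on the ground that “Oak starves substrate early”.

The flasks give all alike: cedar 51.4%, oak 51.2%, larch 50.6%.

    substrate + reagent + target → 2 target (k = 4.90 L² mol⁻² s⁻¹)
    substrate + reagent → target (k = 0.00380 L mol⁻¹ s⁻¹)
    reagent + target → over-reaction product (k = 0.270 L mol⁻¹ s⁻¹)
    crystals ⇌ target, rate k4*(cs4 - [target]) while solid is left; crystals form when [target] > cs4 (solubility = 11.0 mM, k = 2.20 s⁻¹)

In larch, reagent used by the substrate step over that used by the over-reaction step falls from 1.9 at 1.19 min to 1.2 at 4.00 min. K times larch's final substrate, 44.2% of the charge, gives 1.30 for that ratio. Larch stopped at 1.5 min has 65.3% of its substrate left, so K gives a share of 58.1%. That flask gives 59.1%.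

The numbers in the tables come from a simulation with constants of no real substance.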